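**Retrosynthetic overview**
1. 26 ⇐ desilylation ⇐ ligand-controlled Ni/Cr isopropenylation (sets C14) ⇐ anti-Markovnikov Wacker oxidation of the allyl arm of macrocycle 22.
2. 22 ⇐ Mitsunobu acylation with inversion at C4 ⇐ matched Sharpless epoxidation (C5, C6) ⇐ Nozaki–Hiyama–Kishi closure of the 11-membered ring at C4–C5 (19).
3. Acyclic iodo-enal 18 ⇐ E-selective Wittig reaction (C9=C10) of aldehyde-acid 6 and ylide 13, which comes from pent-3-yn-1-ol.
4. 6 ⇐ ozonolytic opening of silyl dienol ether 4 ⇐ enantioselective desymmetrising 1,4-hydrosilylation of achiral dienone 3 ⇐ oxidative para-allylation (dearomatisation) of p-cresol. The seven cresol carbons become C1, C1-CH3, C2, C3, C4, C10 and C11.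
5. Ring order: the cresol six-ring is kept only until step 3, then the 11-membered carbocycle forms (step 10), then the oxirane (step 11).

Locants used below: ring C1 (quaternary)–C2=C3–C4(O)–C5(Me)–C6–C7–C8–C9(CH2O)=C10–C11; side chain C12–C13–C14(O)–C15(Me)=C16H2.
Assumption: in the ligand-controlled steps 2, 10 and 14 the ligand antipode that gives the drawn configuration is used, because no reliable mnemonic exists for these substrates and the sense must be checked on the first run.

**Step 1**
Reactants: 1 p-cresol (4-methylphenol); 2 allyltrimethylsilane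
Product: 3 4-methyl-4-(prop-2-en-1-yl)cyclohexa-2,5-dien-1-one
Conditions: PhI(OAc)2 (1.2 equiv), 2 (3 equiv), (CF3)2CHOH, 0 °C, 15 min
Reagents that add atoms: none
Why: Oxidative dearomatisation (oxidative Hosomi–Sakurai allylation), in which PhI(OAc)2 in HFIP turns the phenol into a phenoxenium-type electrophile that the allylsilane captures at the methyl-bearing para carbon, creating the quaternary carbon C1 in a dienone that is still achiral (Cs).

**Step 2 (key step)**
Reactants: 3 4-methyl-4-(prop-2-en-1-yl)cyclohexa-2,5-dien-1-one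
Product: 4 (R)-dimethyl{[4-methyl-4-(prop-2-en-1-yl)cyclohexa-1,5-dien-1-yl]oxy}(phenyl)silane
Conditions: Cu(OAc)2·H2O (5 mol %), DTBM-SEGPHOS (5.5 mol %), PhMe2SiH (1.1 equiv), toluene, −50 °C; filtration through Et3N-deactivated silica
Reagents that add atoms: dimethylphenylsilane C[SiH](C)c1ccccc1
Why: Proposed new method: a bisphosphine–CuH catalyst hydrocuprates one of the two enantiotopic enone C=C bonds of Cs-symmetric 3 (hydride goes to the future C11 on the ring face anti to the larger allyl group, and the ligand decides which C=C presents that face), the copper dienolate is silylated by Si–H σ-bond metathesis so that 4 is no longer an acceptor and cannot be over-reduced, and C1 thereby becomes the (R)-stereocentre; the closest known reaction types are CuH-catalysed asymmetric conjugate hydrosilylation of cyclic enones and the Rh- or ene-reductase-catalysed desymmetrising conjugate reduction of 4,4-disubstituted cyclohexadienones, and the new elements are Me/allyl discrimination and isolation of the cross-conjugated silyl dienol ether.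

**Step 3**
Reactants: 4 (R)-silyl dienol ether
Product: 6 (2Z,4R)-4-methyl-4-(2-oxoethyl)hepta-2,6-dienoic acid, via silyl ester 5 (not isolated)
Conditions: O3 (1.0 equiv, titrated CH2Cl2 solution), pyridine (3 equiv), CH2Cl2, −78 °C; then pH 5 buffer/THF, 0 °C
Reagents that add atoms: ozone [O-][O+]=O
Why: Chemoselective Criegee ozonolysis (pyridine-promoted reductive variant) of the silyl enol ether C4=C10, which is far more electron-rich than the neopentyl-shielded C2=C3 and the monosubstituted allyl group, opens the ring to C10HO and the C4 acid in one operation and leaves C1 untouched.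

**Step 4**
Reactants: 7 pent-3-yn-1-ol
Product: 9 (E)-4-iodopent-3-en-1-ol, via alkenylzirconocene 8 (not isolated)
Conditions: Cp2Zr(H)Cl (2.3 equiv), THF, rt → 40 °C, 2 h; I2 (1.1 equiv), −20 °C; aq Na2S2O3
Reagents that add atoms: iodine II
Why: Hydrozirconation–iodinolysis, in which the first equivalent of Schwartz reagent forms the alkoxide, the second adds H–Zr syn and (after equilibration by excess reagent) places Zr on the less hindered methyl-bearing carbon, and I2 cleaves C–Zr with retention, fixing the later E-C5=C6 geometry.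

**Step 5**
Reactants: 9 (E)-4-iodopent-3-en-1-ol
Product: 10 (E)-2,5-diiodopent-2-ene
Conditions: I2, PPh3, imidazole, CH2Cl2, 0 °C
Reagents that add atoms: iodine II
Why: Appel-type (Garegg–Samuelsson) iodination proceeds by SN2 at the primary carbinol, and the vinyl iodide is inert.

**Step 6**
Reactants: 10 (E)-2,5-diiodopent-2-ene; 11 methyl (triphenylphosphoranylidene)acetate
Product: 13 methyl (E)-6-iodo-2-(triphenylphosphoranylidene)hept-5-enoate, via phosphonium iodide 12 (not isolated)
Conditions: 11 (2.1 equiv), MeCN, 80 °C, 24 h; filter off the salt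
Reagents that add atoms: none
Why: C-alkylation of a stabilised ylide followed by transylidation, in which the soft ylide carbon displaces only the primary iodide (SN2) and the second equivalent of 11 deprotonates salt 12.

**Step 7**
Reactants: 6 (2Z,4R)-4-methyl-4-(2-oxoethyl)hepta-2,6-dienoic acid; 13 ylide
Product: 14 (2Z,4R,6E,10E)-11-iodo-7-(methoxycarbonyl)-4-methyl-4-(prop-2-en-1-yl)dodeca-2,6,10-trienoic acid
Conditions: toluene, 80 °C, 12 h
Reagents that add atoms: none
Why: Wittig olefination with an α-branched stabilised ylide gives the E-enoate (ester trans to C11, so C8 is cis to C11 as in the target), and the free carboxylic acid is tolerated because carboxylic acids catalyse rather than quench stabilised ylides.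

**Step 8**
Reactants: 14 acid–ester
Product: 17 (2E,4R,6E,10E)-7-(hydroxymethyl)-11-iodo-4-methyl-4-(prop-2-en-1-yl)dodeca-2,6,10-trienal, via acyl imidazolide 15 (not isolated), via Z-enal 16 (not isolated)
Conditions: CDI (1.1 equiv), CH2Cl2, rt, 1 h; DIBAL-H (5 equiv), −78 °C, 1 h; Rochelle salt; crude product, DABCO (20 mol %), CH2Cl2, rt
Reagents that add atoms: 1,1'-carbonyldiimidazole O=C(n1ccnc1)n1ccnc1 (imidazolyl group present in 15 only)
Why: Staab activation and partial reduction, in which the N-acylimidazole gives a tetrahedral aluminate that is stable at −78 °C and releases the aldehyde only on work-up while the methyl enoate is reduced fully to the allylic alcohol, after which DABCO isomerises the Z-enal to the E-enal by reversible conjugate addition, driven by relief of strain between CHO and quaternary C1.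

**Step 9**
Reactants: 17 hydroxy-enal
Product: 18 (2E,4R,6E,10E)-7-{[(tert-butyldimethylsilyl)oxy]methyl}-11-iodo-4-methyl-4-(prop-2-en-1-yl)dodeca-2,6,10-trienal
Conditions: TBSCl (1.2 equiv), imidazole (2 equiv), CH2Cl2, 0 °C
Reagents that add atoms: tert-butyldimethylsilyl chloride CC(C)(C)[Si](C)(C)Cl
Why: Silyl ether formation masks the primary allylic alcohol so that only the C4 hydroxyl can direct the epoxidation and be acylated later.

**Step 10**
Reactants: 18 iodo-enal
Product: 19 (1R,2E,6E,9R,10E)-6-{[(tert-butyldimethylsilyl)oxy]methyl}-2,9-dimethyl-9-(prop-2-en-1-yl)cycloundeca-2,6,10-trien-1-ol (target locants 1R,4R)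
Conditions: CrCl2 (8 equiv), Kishi-type oxazoline–sulfonamide ligand L* (8.8 equiv), Et3N (8.8 equiv), NiCl2·dmp (5 mol %), THF/MeCN, 18 added over 12 h to 2 mM, rt
Reagents that add atoms: none
Why: Nozaki–Hiyama–Kishi macrocyclisation, in which Ni inserts into the C–I bond, transmetalation gives an alkenyl–Cr(III) species with retention of the E geometry, and 1,2-addition to the enal closes a zerumbol-type 11-ring; C4 (R) is set by the chiral Cr complex because the remote C1 (Me versus allyl) exerts little bias, and any 4S epimer is inert in step 11 and is removed there.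

**Step 11**
Reactants: 19 (4R)-bis-allylic alcohol
Product: 20 5,6-epoxide of 19 (target locants 1R,4R,5R,6R; C5 reads R only because the free OH lowers the CIP rank of C4, and the oxirane is that of the target)
Conditions: Ti(OiPr)4 (20 mol %), D-(−)-DIPT (24 mol %), t-BuOOH (1.5 equiv), 4 Å MS, CH2Cl2, −20 °C
Reagents that add atoms: tert-butyl hydroperoxide CC(C)(C)OO
Why: Sharpless asymmetric epoxidation in its matched (fast kinetic-resolution) pairing, because with D-(−)-tartrate the (4R)-carbinol/C5=C6 combination is the fast one and gives the erythro epoxy alcohol with oxygen on the face required for C5 and C6, while C2=C3 is the mismatched and less nucleophilic alkene and the unactivated or silyl-protected alkenes do not react; in the E-cycloundecene C3 lies on the inner face, so the OH group and the open outer face are syn.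

**Step 12**
Reactants: 20 (4R)-epoxy alcohol; 21 3-methylbut-2-enoic acid (senecioic acid)
Product: 22 (1R,4S,5S,6R)-4-O-senecioyl 5,6-epoxy macrocycle carrying C9-CH2OTBS plus the C1 allyl group
Conditions: PPh3 (2 equiv), DIAD (2 equiv), 21 (2 equiv), toluene, 0 °C → rt
Reagents that add atoms: none
Why: Mitsunobu esterification, in which SN2 displacement of the allylic oxyphosphonium ion by senecioate inverts C4 (R → S), turning the erythro epoxy alcohol into the threo relationship of the target and installing the ester in the same operation under neutral conditions that avoid deconjugation of the senecioate and Payne rearrangement.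

**Step 13**
Reactants: 22 allyl macrocycle
Product: 23 C14 aldehyde (the C1 allyl group of 22 converted into CH2CH2CHO)
Conditions: PdCl2(PhCN)2 (12 mol %), CuCl2·2H2O (12 mol %), AgNO2 (6 mol %), t-BuOH/MeNO2 15:1, O2 (1 atm), rt
Reagents that add atoms: dioxygen O=O
Why: Nitrite-modified aldehyde-selective (anti-Markovnikov) Wacker oxidation works because only the monosubstituted alkene binds Pd(II), and the quaternary C1 next to the allylic CH2 further disfavours attack at the internal carbon.

**Step 14**
Reactants: 23 aldehyde; 24 2-bromopropene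
Product: 25 (14R)-allylic alcohol (the C9-CH2OTBS ether of the target)
Conditions: CrCl2 (4 equiv), Kishi-type oxazoline–sulfonamide ligand L* (4.4 equiv), Et3N (4.4 equiv), NiCl2·dmp (2 mol %), 24 (2 equiv), THF, rt
Reagents that add atoms: none
Why: Ligand-controlled asymmetric Ni/Cr (NHK) alkenylation, in which the 2-propenyl–Cr(III) sulfonamide complex adds to one aldehyde face and sets the remote C14 (R) purely by reagent control, while the ester, epoxide and silyl ether are inert to Cr(II)/Cr(III).

**Step 15**
Reactants: 25 silyl ether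
Product: 26 target CNP0309478.1
Conditions: TBAF (1.5 equiv), AcOH (1.5 equiv), THF, 0 °C → rt
Reagents that add atoms: none
Why: Fluoride-mediated desilylation buffered with AcOH frees the primary allylic alcohol without touching the epoxide or the senecioate, and no stereocentre is involved.

**Compound list**
1 | p-cresol | Cc1ccc(O)cc1 | starting material
2 | allyltrimethylsilane | C=CC[Si](C)(C)C | starting material
3 | 4-methyl-4-(prop-2-en-1-yl)cyclohexa-2,5-dien-1-one | C=CCC1(C)C=CC(=O)C=C1 | intermediate
4 | (R)-dimethyl{[4-methyl-4-(prop-2-en-1-yl)cyclohexa-1,5-dien-1-yl]oxy}(phenyl)silane | C=CC[C@@]1(C)C=CC(O[Si](C)(C)c2ccccc2)=CC1 | intermediate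
5 | dimethyl(phenyl)silyl (2Z,4R)-4-methyl-4-(2-oxoethyl)hepta-2,6-dienoate | C=CC[C@@](CC=O)(C)/C=C\C(=O)O[Si](C)(C)c1ccccc1 | intermediate
6 | (2Z,4R)-4-methyl-4-(2-oxoethyl)hepta-2,6-dienoic acid | C=CC[C@@](CC=O)(C)/C=C\C(=O)O | intermediate
7 | pent-3-yn-1-ol | CC#CCCO | starting material
8 | (E)-alkenylzirconocene chloride / zirconocene alkoxide from 7 | C/C(=C\CCO[Zr](Cl)(C1C=CC=C1)C1C=CC=C1)[Zr](Cl)(C1C=CC=C1)C1C=CC=C1 | intermediate
9 | (E)-4-iodopent-3-en-1-ol | C/C(I)=C\CCO | intermediate
10 | (E)-2,5-diiodopent-2-ene | C/C(I)=C\CCI | intermediate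
11 | methyl (triphenylphosphoranylidene)acetate | COC(=O)C=P(c1ccccc1)(c1ccccc1)c1ccccc1 | starting material
12 | [(E)-6-iodo-1-methoxy-1-oxohept-5-en-2-yl]triphenylphosphonium iodide | COC(=O)C(CC/C=C(\C)I)[P+](c1ccccc1)(c1ccccc1)c1ccccc1.[I-] | intermediate
13 | methyl (E)-6-iodo-2-(triphenylphosphoranylidene)hept-5-enoate | COC(=O)C(CC/C=C(\C)I)=P(c1ccccc1)(c1ccccc1)c1ccccc1 | intermediate
14 | (2Z,4R,6E,10E)-11-iodo-7-(methoxycarbonyl)-4-methyl-4-(prop-2-en-1-yl)dodeca-2,6,10-trienoic acid | C=CC[C@@](C/C=C(\CC/C=C(\C)I)C(=O)OC)(C)/C=C\C(=O)O | intermediate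
15 | N-acylimidazole of 14 | C=CC[C@@](C/C=C(\CC/C=C(\C)I)C(=O)OC)(C)/C=C\C(=O)n1ccnc1 | intermediate
16 | (2Z)-isomer of 17 | C=CC[C@@](C/C=C(\CC/C=C(\C)I)CO)(C)/C=C\C=O | intermediate
17 | (2E,4R,6E,10E)-7-(hydroxymethyl)-11-iodo-4-methyl-4-(prop-2-en-1-yl)dodeca-2,6,10-trienal | C=CC[C@@](C/C=C(\CC/C=C(\C)I)CO)(C)/C=C/C=O | intermediate
18 | TBS ether of 17 | C=CC[C@@](C/C=C(\CC/C=C(\C)I)CO[Si](C)(C)C(C)(C)C)(C)/C=C/C=O | intermediate
19 | (1R,2E,6E,9R,10E)-6-(TBSO-methyl)-2,9-dimethyl-9-allylcycloundeca-2,6,10-trien-1-ol (target locants 1R,4R) | C=CC[C@@]1(C)/C=C/[C@@H](O)/C(C)=C/CC/C(CO[Si](C)(C)C(C)(C)C)=C\C1 | intermediate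
20 | (4R)-5,6-epoxy alcohol (target locants 1R,4R,5R,6R) | C=CC[C@@]1(C)/C=C/[C@@H](O)[C@@]2(C)O[C@@H]2CC/C(CO[Si](C)(C)C(C)(C)C)=C\C1 | intermediate
21 | 3-methylbut-2-enoic acid | CC(C)=CC(=O)O | starting material
22 | (1R,4S,5S,6R)-4-senecioate, C9-CH2OTBS, C1-allyl | C=CC[C@@]1(C)/C=C/[C@H](OC(=O)C=C(C)C)[C@@]2(C)O[C@@H]2CC/C(CO[Si](C)(C)C(C)(C)C)=C\C1 | intermediate
23 | C14 aldehyde | O=CCC[C@@]1(C)/C=C/[C@H](OC(=O)C=C(C)C)[C@@]2(C)O[C@@H]2CC/C(CO[Si](C)(C)C(C)(C)C)=C\C1 | intermediate
24 | 2-bromopropene | C=C(C)Br | starting material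
25 | (14R)-alcohol, C9-CH2OTBS | C=C(C)[C@H](O)CC[C@@]1(C)/C=C/[C@H](OC(=O)C=C(C)C)[C@@]2(C)O[C@@H]2CC/C(CO[Si](C)(C)C(C)(C)C)=C\C1 | intermediate
26 | CNP0309478.1 (1R,4S,5S,6R,14R) | C=C(C)[C@H](O)CC[C@@]1(C)/C=C/[C@H](OC(=O)C=C(C)C)[C@@]2(C)O[C@@H]2CC/C(CO)=C\C1 | target

**Totals**
- Total step count: 15.
- Longest linear sequence: 12 steps (steps 1–3 then 7–15; the branch through steps 4–6 then 7–15 is equally long).

**Three steps most likely to fail**

Step 2. The risk is insufficient Me/allyl discrimination, which would give low ee. The fallback sets out from 3 and comes back at 4. An OYE-type ene-reductase (enantiocomplementary enzymes are available; NADP+/glucose dehydrogenase recycling, buffer, 30 °C) reduces one enantiotopic C=C to (S)-4-methyl-4-(prop-2-en-1-yl)cyclohex-2-en-1-one F1. Kinetic α′-deprotonation with LDA at −78 °C and O-silylation with PhMe2SiCl then returns 4.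

Step 10. The 11-ring is strained, and C4 depends on a ligand that has not been tested on this enal. The fallback sets out from 18 and comes back at 19, and it separates ring closure from C4 control. The closure is run with the plain achiral CrCl2/NiCl2 system in DMSO. The resulting mixture of 19 and the (4S)-epimeric macrocyclic alcohol F2 is oxidised with MnO2 to the zerumbone-type cross-conjugated macrocyclic dienone F3. Reduction with (S)-Me-CBS/catecholborane, in which the α-methyl-alkenyl arm acts as the large group, returns 19.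

Step 12. This is an SN2 reaction at a hindered, allylic, epoxide-flanked carbon with a weakly acidic partner, and SN2′ or ionisation could compete. The fallback sets out from 20 and comes back at 22, and it separates inversion from acylation. A Mitsunobu reaction with the much more acidic 4-nitrobenzoic acid gives the inverted (4S)-4-nitrobenzoate F4. Brief K2CO3/MeOH methanolysis gives the (4S)-epoxy alcohol F5. Steglich esterification with 21 (DCC, DMAP, CH2Cl2, retention) then gives 22.

**Further compounds**
F1 | step 2 | (S)-4-methyl-4-(prop-2-en-1-yl)cyclohex-2-en-1-one | C=CC[C@@]1(C)C=CC(=O)CC1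
F2 | step 10 | (4S)-epimeric macrocyclic alcohol | C=CC[C@@]1(C)/C=C/[C@H](O)/C(C)=C/CC/C(CO[Si](C)(C)C(C)(C)C)=C\C1
F3 | step 10 | zerumbone-type cross-conjugated macrocyclic dienone | C=CC[C@@]1(C)/C=C/C(=O)/C(C)=C/CC/C(CO[Si](C)(C)C(C)(C)C)=C\C1
F4 | step 12 | inverted (4S)-4-nitrobenzoate | C=CC[C@@]1(C)/C=C/[C@H](OC(=O)c3ccc([N+](=O)[O-])cc3)[C@@]2(C)O[C@@H]2CC/C(CO[Si](C)(C)C(C)(C)C)=C\C1
F5 | step 12 | (4S)-epoxy alcohol | C=CC[C@@]1(C)/C=C/[C@H](O)[C@@]2(C)O[C@@H]2CC/C(CO[Si](C)(C)C(C)(C)C)=C\C1
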